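**Plan**

- Numbering as in the eremophilanes: ring A = C1–C5 and C10 (ester oxygen on C3, methyl on C4, quaternary C5 with its methyl); ring B = C5–C10 (C6=C7, 2-hydroxypropan-2-yl on C7, carbonyl C8, C9=C10).
- Cuts, in order: the ester C–O bond at C3; the ring B bonds C5–C6 and C7–C8, which takes out an alkyne C6≡C7 and leaves a cyclobutenone C8(=O)–C9H=C10–C5 fused to ring A; then C8–C9 and C5–C10 of that four-membered ring; then C3–C4 (aldol).
- Enabling feature: because C5 is quaternary, ring B is a cyclohexa-2,5-dienone that cannot become a phenol. Its segment O=C8–C9H=C10–C5 is the [2+2] retron of a keteniminium C5=C8=N+ and a terminal alkyne C9≡C10 that the chain C4–C3–C2–C1 already holds on C5.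
- Forward: aldol (C3–C4), ethyl ketone, α-diazo ketone, Wolff rearrangement to an amide; one [2+2] event closes the cyclobutenone and ring A together; the strained C5–C8 bond then takes up a two-carbon alkyne to give ring B; desilylation and esterification with the separately made (Z)-acid finish the route.
- Stereochemistry: C3 and C4 come from the oxazolidinone-controlled syn-aldol. C5 comes from the chair transition state of the [2+2] step, which funnels both C5 epimers of the amide through a planar keteniminium. The ring expansion should retain C5. The (Z)-alkene comes from a chelation-controlled enol tosylate and a retentive addition–elimination.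

Key step: step 7

**Step 1**
Reactants: 1 (S)-4-benzyl-3-propionyloxazolidin-2-one; 2 pent-4-ynal
Product: 4 (4S)-4-benzyl-3-[(2S,3R)-3-hydroxy-2-methylhept-6-ynoyl]oxazolidin-2-one, via (Z)-boron enolate 3 (not isolated)
Conditions: n-Bu2BOTf, i-Pr2NEt, CH2Cl2, 0 °C; 2, −78 to 0 °C; pH 7 sodium phosphate buffer, MeOH, 30% H2O2
Reagents that add atoms: di-n-butylboron triflate, CCCCB(CCCC)OS(=O)(=O)C(F)(F)F (gives the Bu2B group of 3; no reagent atoms remain in 4)
Why: Evans syn-aldol reaction; the (Z)-boron enolate 3 reacts through a closed Zimmerman–Traxler chair on the face away from the benzyl group, which should set the C3 carbinol and the C4 methyl centre of the target as the (2S,3R) syn pair.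

**Step 2**
Reactants: 4 (4S)-4-benzyl-3-[(2S,3R)-3-hydroxy-2-methylhept-6-ynoyl]oxazolidin-2-one
Product: 5 (2S,3R)-3-hydroxy-N-methoxy-N,2-dimethylhept-6-ynamide
Conditions: MeNHOMe·HCl, AlMe3, CH2Cl2, −20 to 0 °C; aq. HCl (1 M)
Reagents that add atoms: N,O-dimethylhydroxylamine hydrochloride, CNOC.Cl
Why: Weinreb amide formation by aluminium amide transamidation; the free β-hydroxyl group directs attack to the exocyclic carbonyl, so the auxiliary should be released without epimerization.

**Step 3**
Reactants: 5 (2S,3R)-3-hydroxy-N-methoxy-N,2-dimethylhept-6-ynamide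
Product: 6 (2S,3R)-3-(tert-butyldimethylsilyloxy)-N-methoxy-N,2-dimethylhept-6-ynamide
Conditions: TBSOTf, 2,6-lutidine, CH2Cl2, −78 to 0 °C; aq. NaHCO3
Reagents that add atoms: tert-butyldimethylsilyl triflate, CC(C)(C)[Si](C)(C)OS(=O)(=O)C(F)(F)F
Why: Silylation of a secondary alcohol; the bulky silyl ether should survive the Grignard, enolate, photochemical, amide-activation and nickel steps and leaves with fluoride.

**Step 4**
Reactants: 6 (2S,3R)-3-(tert-butyldimethylsilyloxy)-N-methoxy-N,2-dimethylhept-6-ynamide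
Product: 7 (4S,5R)-5-(tert-butyldimethylsilyloxy)-4-methylnon-8-yn-3-one
Conditions: EtMgBr (2.5 equiv), THF, −20 to 0 °C; aq. NH4Cl
Reagents that add atoms: ethylmagnesium bromide, CC[Mg]Br
Why: Weinreb ketone synthesis; the chelated tetrahedral adduct stops at the ketone stage, and any magnesium acetylide formed from the terminal alkyne is returned on quench.

**Step 5**
Reactants: 7 (4S,5R)-5-(tert-butyldimethylsilyloxy)-4-methylnon-8-yn-3-one
Product: 9 (4S,5R)-5-(tert-butyldimethylsilyloxy)-2-diazo-4-methylnon-8-yn-3-one, via trifluoroacetyl diketone 8 (not isolated)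
Conditions: LiN(SiMe3)2, THF, −78 °C; CF3CO2CH2CF3; aq. HCl (5%); then MsN3, Et3N, H2O (1 equiv), MeCN, rt
Reagents that add atoms: 2,2,2-trifluoroethyl trifluoroacetate, O=C(OCC(F)(F)F)C(F)(F)F (trifluoroacetyl group of 8 only); methanesulfonyl azide, CS(=O)(=O)N=[N+]=[N-] (diazo nitrogen atoms of 9)
Why: Deacylative Regitz-type diazo transfer; kinetic enolization takes place at the unhindered ethyl CH2 and not at the C4 methine, so the α-stereocentre and the β-silyloxy group should be untouched.

**Step 6**
Reactants: 9 (4S,5R)-5-(tert-butyldimethylsilyloxy)-2-diazo-4-methylnon-8-yn-3-one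
Product: 11 1-[(3R,4R)-4-(tert-butyldimethylsilyloxy)-2,3-dimethyloct-7-ynoyl]pyrrolidine as a mixture of C2 epimers, via ketene 10 (not isolated)
Conditions: hν (300 nm, Pyrex), pyrrolidine (3 equiv), THF, rt
Reagents that add atoms: pyrrolidine, C1CCNC1
Why: Photochemical Wolff rearrangement; loss of N2 with 1,2-shift of the C4 carbon (retention at the migrating centre) gives ketene 10, which pyrrolidine traps, and the new α-centre (C5 of the target) may form as a mixture because it becomes trigonal again in step 7.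

**Step 7**
Reactants: 11 1-[(3R,4R)-4-(tert-butyldimethylsilyloxy)-2,3-dimethyloct-7-ynoyl]pyrrolidine
Product: 14 (4R,5R,6R)-4-(tert-butyldimethylsilyloxy)-5,6-dimethylbicyclo[4.2.0]oct-1(8)-en-7-one, via keteniminium triflate 12 (not isolated), via bicyclic iminium triflate 13 (not isolated)
Conditions: Tf2O, 2,4,6-collidine, ClCH2CH2Cl, −20 °C to reflux; then aq. NaHCO3, rt
Reagents that add atoms: water, O (carbonyl oxygen of 14); trifluoromethanesulfonic anhydride, O=S(=O)(OS(=O)(=O)C(F)(F)F)C(F)(F)F (triflate counter-ion of 12 and 13 only)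
Why: Tf2O converts amide 11 into its O-triflyl iminium salt and collidine removes the C5 proton; in the resulting keteniminium 12, C5 is trigonal, so both C5 epimers of 11 converge, and the electrophilic central carbon C8 adds to the terminal alkyne carbon C9 while the enamine-like carbon C5 closes onto the developing vinyl cation at C10, giving iminium salt 13, which water hydrolyses to 14. The closest known reaction types are the [2+2] cycloaddition of keteniminium salts with alkynes to give cyclobutenones and the intramolecular keteniminium–alkene [2+2] cycloaddition that gives bicyclo[4.2.0]octanones. The four-membered ring closes in the [2+2] sense through the bonds C8–C9 and C5–C10, and ring A closes by the same C5–C10 bond as a 6-exo-dig attack on the alkyne held by the four-carbon tether C4–C3–C2–C1. The new quaternary stereocentre C5 is controlled by the C4 and C3 stereocentres through a chair-like six-membered transition state in which C4–CH3 and C3–OTBS are equatorial and C5–CH3 is axial (cis to C4–CH3); the competing chair would force C3–OTBS into a 1,3-diaxial clash with C5–CH3. The step needs C8-to-C9 regiochemistry, secured by the tether (only the fused mode is possible) and by the preference for the more substituted vinyl cation at C10, and it needs chemoselectivity for the alkyne over the C3 oxygen, secured by the bulky, weakly nucleophilic silyl ether and the hindered base.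

**Step 8**
Reactants: 14 (4R,5R,6R)-4-(tert-butyldimethylsilyloxy)-5,6-dimethylbicyclo[4.2.0]oct-1(8)-en-7-one; 15 2-methyl-2-(trimethylsilyloxy)but-3-yne
Product: 16 (4aR,5R,6R)-6-(tert-butyldimethylsilyloxy)-4a,5-dimethyl-3-[2-(trimethylsilyloxy)propan-2-yl]-5,6,7,8-tetrahydronaphthalen-2(4aH)-one
Conditions: Ni(cod)2 (10 mol %), PPh3 (20 mol %), toluene, 0 °C to rt, slow addition of 15
Reagents that add atoms: none
Why: Proposed new method: zerovalent nickel should insert into the strained acyl–C(sp3) bond C8–C5 of 14 to give an allyl(acyl)nickel metallacycle (an η4-vinylketene complex), alkyne 15 should insert with its unsubstituted carbon bonding to the congested quaternary C5 and its silyloxy-substituted carbon on nickel, and acyl–vinyl reductive elimination (C7–C8) should release the cross-conjugated dienone, which cannot tautomerize to a phenol because C5 is quaternary; nickel stays on one face of the allyl unit, so C6 should take the place of C8 with retention at C5, and the closest known reaction type is the Ni(cod)2-catalysed [4+2] union of cyclobutenones with alkynes to give phenols (with the related rhodium-catalysed "cut-and-sew" insertions into cyclobutanones), which has not been shown for 4,4-disubstituted cyclobutenones.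

**Step 9**
Reactants: 16 (4aR,5R,6R)-6-(tert-butyldimethylsilyloxy)-4a,5-dimethyl-3-[2-(trimethylsilyloxy)propan-2-yl]-5,6,7,8-tetrahydronaphthalen-2(4aH)-one
Product: 17 (4aR,5R,6R)-6-hydroxy-3-(2-hydroxypropan-2-yl)-4a,5-dimethyl-5,6,7,8-tetrahydronaphthalen-2(4aH)-one
Conditions: Bu4NF, AcOH, THF, rt to 40 °C
Reagents that add atoms: none
Why: Fluoride cleavage of both silyl ethers; buffering with acetic acid should protect the dienone and the tertiary allylic alcohol from base and from acid-induced dehydration.

**Step 10**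
Reactants: 18 ethyl 2-formylpropanoate
Product: 19 ethyl (2Z)-2-methyl-3-(tosyloxy)prop-2-enoate
Conditions: TsCl, N-methylimidazole, LiOH, MeCN, 0 °C
Reagents that add atoms: p-toluenesulfonyl chloride, Cc1ccc(cc1)S(=O)(=O)Cl
Why: Stereoselective enol tosylation; the lithium chelate between the enolate oxygen and the ester carbonyl holds these two groups cis, so O-sulfonylation should give the (Z)-enol tosylate.

**Step 11**
Reactants: 19 ethyl (2Z)-2-methyl-3-(tosyloxy)prop-2-enoate
Product: 20 ethyl (2Z)-2-methyl-3-(methylsulfanyl)prop-2-enoate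
Conditions: NaSMe (1.0 equiv), THF, −20 to 0 °C
Reagents that add atoms: sodium methanethiolate, [Na+].[S-]C
Why: Nucleophilic vinylic substitution by addition–elimination; the ester-stabilized carbanion should expel tosylate after the shorter 60° rotation, which gives retention, and one equivalent of thiolate at low temperature avoids thiolate-mediated isomerization of the product.

**Step 12**
Reactants: 20 ethyl (2Z)-2-methyl-3-(methylsulfanyl)prop-2-enoate
Product: 21 (2Z)-2-methyl-3-(methylsulfanyl)prop-2-enoic acid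
Conditions: LiOH, THF–H2O, 0 °C to rt; aq. HCl to pH 3
Reagents that add atoms: lithium hydroxide, [Li+].[OH-] (oxygen of the carboxylic acid OH)
Why: Ester saponification; the electron-rich β-thioacrylate is a poor acceptor for hydroxide, so the alkene geometry should be kept.

**Step 13**
Reactants: 17 (4aR,5R,6R)-6-hydroxy-3-(2-hydroxypropan-2-yl)-4a,5-dimethyl-5,6,7,8-tetrahydronaphthalen-2(4aH)-one; 21 (2Z)-2-methyl-3-(methylsulfanyl)prop-2-enoic acid
Product: 22 (1R,2R,8aR)-7-(2-hydroxypropan-2-yl)-1,8a-dimethyl-6-oxo-1,2,3,4,6,8a-hexahydronaphthalen-2-yl (2Z)-2-methyl-3-(methylsulfanyl)prop-2-enoate (CNP0150028.1)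
Conditions: DCC, DMAP (0.2 equiv), CH2Cl2, 0 °C to rt
Reagents that add atoms: none
Why: Steglich esterification; only the secondary C3 hydroxyl should be acylated because the tertiary C11 hydroxyl is too hindered, and the low temperature should keep the (Z)-vinyl sulfide from isomerizing.

**Compound list**

1 | (S)-4-benzyl-3-propionyloxazolidin-2-one | CCC(=O)N1[C@@H](Cc2ccccc2)COC1=O | starting material
2 | pent-4-ynal | C#CCCC=O | starting material
3 | (4S)-4-benzyl-3-[(1Z)-1-(dibutylboranyloxy)prop-1-enyl]oxazolidin-2-one | C/C=C(\OB(CCCC)CCCC)N1[C@@H](Cc2ccccc2)COC1=O | intermediate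
4 | (4S)-4-benzyl-3-[(2S,3R)-3-hydroxy-2-methylhept-6-ynoyl]oxazolidin-2-one | C#CCC[C@@H](O)[C@H](C)C(=O)N1[C@@H](Cc2ccccc2)COC1=O | intermediate
5 | (2S,3R)-3-hydroxy-N-methoxy-N,2-dimethylhept-6-ynamide | C#CCC[C@@H](O)[C@H](C)C(=O)N(C)OC | intermediate
6 | (2S,3R)-3-(tert-butyldimethylsilyloxy)-N-methoxy-N,2-dimethylhept-6-ynamide | C#CCC[C@@H](O[Si](C)(C)C(C)(C)C)[C@H](C)C(=O)N(C)OC | intermediate
7 | (4S,5R)-5-(tert-butyldimethylsilyloxy)-4-methylnon-8-yn-3-one | C#CCC[C@@H](O[Si](C)(C)C(C)(C)C)[C@H](C)C(=O)CC | intermediate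
8 | (5S,6R)-6-(tert-butyldimethylsilyloxy)-1,1,1-trifluoro-3,5-dimethyldec-9-yne-2,4-dione (C3 epimers) | C#CCC[C@@H](O[Si](C)(C)C(C)(C)C)[C@H](C)C(=O)C(C)C(=O)C(F)(F)F | intermediate
9 | (4S,5R)-5-(tert-butyldimethylsilyloxy)-2-diazo-4-methylnon-8-yn-3-one | C#CCC[C@@H](O[Si](C)(C)C(C)(C)C)[C@H](C)C(=O)C(C)=[N+]=[N-] | intermediate
10 | (3R,4R)-4-(tert-butyldimethylsilyloxy)-2,3-dimethylocta-1-en-7-yn-1-one (ketene) | C#CCC[C@@H](O[Si](C)(C)C(C)(C)C)[C@H](C)C(C)=C=O | intermediate
11 | 1-[(3R,4R)-4-(tert-butyldimethylsilyloxy)-2,3-dimethyloct-7-ynoyl]pyrrolidine (C2 epimers) | C#CCC[C@@H](O[Si](C)(C)C(C)(C)C)[C@H](C)C(C)C(=O)N1CCCC1 | intermediate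
12 | 1-[(3R,4R)-4-(tert-butyldimethylsilyloxy)-2,3-dimethylocta-1-en-7-yn-1-ylidene]pyrrolidin-1-ium trifluoromethanesulfonate | C#CCC[C@@H](O[Si](C)(C)C(C)(C)C)[C@H](C)C(C)=C=[N+]1CCCC1.[O-]S(=O)(=O)C(F)(F)F | intermediate
13 | 1-[(4R,5R,6R)-4-(tert-butyldimethylsilyloxy)-5,6-dimethylbicyclo[4.2.0]oct-1(8)-en-7-ylidene]pyrrolidin-1-ium trifluoromethanesulfonate | CC(C)(C)[Si](C)(C)O[C@@H]1CCC2=CC(=[N+]3CCCC3)[C@]2(C)[C@H]1C.[O-]S(=O)(=O)C(F)(F)F | intermediate
14 | (4R,5R,6R)-4-(tert-butyldimethylsilyloxy)-5,6-dimethylbicyclo[4.2.0]oct-1(8)-en-7-one | CC(C)(C)[Si](C)(C)O[C@@H]1CCC2=CC(=O)[C@]2(C)[C@H]1C | intermediate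
15 | 2-methyl-2-(trimethylsilyloxy)but-3-yne | C#CC(C)(C)O[Si](C)(C)C | starting material
16 | (4aR,5R,6R)-6-(tert-butyldimethylsilyloxy)-4a,5-dimethyl-3-[2-(trimethylsilyloxy)propan-2-yl]-5,6,7,8-tetrahydronaphthalen-2(4aH)-one | CC(C)(C)[Si](C)(C)O[C@@H]1CCC2=CC(=O)C(C(C)(C)O[Si](C)(C)C)=C[C@]2(C)[C@H]1C | intermediate
17 | (4aR,5R,6R)-6-hydroxy-3-(2-hydroxypropan-2-yl)-4a,5-dimethyl-5,6,7,8-tetrahydronaphthalen-2(4aH)-one | O[C@@H]1CCC2=CC(=O)C(C(C)(C)O)=C[C@]2(C)[C@H]1C | intermediate
18 | ethyl 2-formylpropanoate | CCOC(=O)C(C)C=O | starting material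
19 | ethyl (2Z)-2-methyl-3-(tosyloxy)prop-2-enoate | Cc1ccc(cc1)S(=O)(=O)O/C=C(/C)C(=O)OCC | intermediate
20 | ethyl (2Z)-2-methyl-3-(methylsulfanyl)prop-2-enoate | CS/C=C(/C)C(=O)OCC | intermediate
21 | (2Z)-2-methyl-3-(methylsulfanyl)prop-2-enoic acid | CS/C=C(/C)C(=O)O | intermediate
22 | (1R,2R,8aR)-7-(2-hydroxypropan-2-yl)-1,8a-dimethyl-6-oxo-1,2,3,4,6,8a-hexahydronaphthalen-2-yl (2Z)-2-methyl-3-(methylsulfanyl)prop-2-enoate | CS/C=C(/C)C(=O)O[C@@H]1CCC2=CC(=O)C(C(C)(C)O)=C[C@]2(C)[C@H]1C | target

**Step count**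

Total: 13 steps. Longest linear sequence: 10 steps (steps 1–9 and 13); the acid 21 is made in 3 steps (10–12).

**Steps most likely to fail**

1. Step 8 (nickel-catalysed alkyne insertion). What may go wrong: insertion of 15 in the opposite orientation, oligomerization of the terminal alkyne on nickel before the hindered C5–C6 bond forms, or loss of CO from the metallacycle. Fallback with known chemistry, from 14 back to 16: the alkenyllithium CH2=C(Li)C(CH3)2OSiMe3, made from 2-bromo-3-methyl-3-(trimethylsilyloxy)but-1-ene and t-BuLi at −78 °C, is added to the carbonyl group of 14. On warming, the lithium cyclobutenoxide should undergo the oxy-anion-accelerated 4π ring opening and 6π ring closure known for alkenyllithium adducts of cyclobutenones. The regiochemistry is fixed because the lithiated carbon becomes C7. The cross-conjugated dienolate is trapped with Me3SiCl as the silyl dienol ether F1, and Saegusa–Ito oxidation (Pd(OAc)2, MeCN) introduces the C6=C7 double bond to give 16. In this sequence C5 becomes trigonal and is formed again in the ring closure, so its configuration would have to be confirmed at F1.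

2. Step 7 (keteniminium–alkyne [2+2]). What may go wrong: capture of the keteniminium by the unactivated terminal alkyne may be too slow, so that the activated amide is consumed by attack of the C3 silyl ether oxygen or returns as 11 on hydrolysis. Fallback, from 11 back to 14: semi-hydrogenation (H2, Pd/CaCO3 poisoned with Pb(OAc)2, quinoline) gives the terminal alkene F2, a more nucleophilic partner. The well-established intramolecular keteniminium–alkene [2+2] cycloaddition (Tf2O, collidine, ClCH2CH2Cl, reflux; aq. NaHCO3) should give the cis-fused cyclobutanone F3 through the same chair transition state. Enolization is possible only toward C9 (LiN(SiMe3)2, Me3SiCl) and gives the silyl enol ether F4. Saegusa–Ito oxidation (Pd(OAc)2, MeCN) then restores the C9=C10 double bond of 14.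

3. Step 6 (Wolff rearrangement). What may go wrong: the carbene formed on photolysis may undergo a 1,2-hydrogen shift from the methyl group, giving a vinyl ketone, in competition with the 1,2-shift of the branched C4 carbon. Fallback, from 6 back to 11: MeMgBr converts Weinreb amide 6 into methyl ketone F5. Wittig reaction with Ph3P=CHOMe gives enol ether F6. Mild acid hydrolysis (pyridinium p-toluenesulfonate, aq. acetone) gives aldehyde F7 as a mixture of C2 epimers. Pinnick oxidation (NaClO2, NaH2PO4, 2-methylbut-2-ene) gives acid F8, and coupling with pyrrolidine (EDC·HCl, HOBt) gives 11.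

**Further compounds**

F1 | step 8 | (4aR,5R,6R)-6-(tert-butyldimethylsilyloxy)-4a,5-dimethyl-2-(trimethylsilyloxy)-3-[2-(trimethylsilyloxy)propan-2-yl]-4,4a,5,6,7,8-hexahydronaphthalene | CC(C)(C)[Si](C)(C)O[C@@H]1CCC2=CC(O[Si](C)(C)C)=C(C(C)(C)O[Si](C)(C)C)C[C@]2(C)[C@H]1C
F2 | step 7 | 1-[(3R,4R)-4-(tert-butyldimethylsilyloxy)-2,3-dimethyloct-7-enoyl]pyrrolidine (C2 epimers) | C=CCC[C@@H](O[Si](C)(C)C(C)(C)C)[C@H](C)C(C)C(=O)N1CCCC1
F3 | step 7 | (1R,4R,5R,6S)-4-(tert-butyldimethylsilyloxy)-5,6-dimethylbicyclo[4.2.0]octan-7-one | CC(C)(C)[Si](C)(C)O[C@@H]1CC[C@@H]2CC(=O)[C@]2(C)[C@H]1C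
F4 | step 7 | (1R,4R,5R,6S)-4-(tert-butyldimethylsilyloxy)-5,6-dimethyl-7-(trimethylsilyloxy)bicyclo[4.2.0]oct-7-ene | CC(C)(C)[Si](C)(C)O[C@@H]1CC[C@@H]2C=C(O[Si](C)(C)C)[C@]2(C)[C@H]1C
F5 | step 6 | (3S,4R)-4-(tert-butyldimethylsilyloxy)-3-methyloct-7-yn-2-one | C#CCC[C@@H](O[Si](C)(C)C(C)(C)C)[C@H](C)C(C)=O
F6 | step 6 | (3R,4R)-4-(tert-butyldimethylsilyloxy)-1-methoxy-2,3-dimethylocta-1-en-7-yne (E/Z mixture) | C#CCC[C@@H](O[Si](C)(C)C(C)(C)C)[C@H](C)C(C)=COC
F7 | step 6 | (3R,4R)-4-(tert-butyldimethylsilyloxy)-2,3-dimethyloct-7-ynal (C2 epimers) | C#CCC[C@@H](O[Si](C)(C)C(C)(C)C)[C@H](C)C(C)C=O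
F8 | step 6 | (3R,4R)-4-(tert-butyldimethylsilyloxy)-2,3-dimethyloct-7-ynoic acid (C2 epimers) | C#CCC[C@@H](O[Si](C)(C)C(C)(C)C)[C@H](C)C(C)C(=O)O
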